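## The problem

Target 19 is a benzene ring (ring A) and a pyrrole (ring B) joined only through one ketone carbon. Ring A carries four contiguous substituents: the ketone at C1, hydroxyls at C2 and C4, and the 4-methylpentyl chain at C3; C5 and C6 bear hydrogen. Ring B is attached through its C2, carries chlorine at C4 and C5, and keeps a free N–H. There is no stereocentre, so nothing has to be controlled in space and the whole difficulty is regiochemical. The chain sits between two oxygens, the site of a resorcinol that substitution reaches least selectively in competition with C5, and the ketone must be ortho to only one hydroxyl. The free resorcinol is very electron-rich and would be halogenated or oxidised under the conditions that chlorinate ring B, so it has to stay masked until the end. The dichloropyrrole would not survive hydrogenolysis, dissolving metals or alkyllithium reagents (C–Cl bonds), and excess electrophilic chlorine would attack its C3. The feature that opens the key step is the sequence O–C2, chain–C3, O–C4 next to the carbonyl-bearing C1. C3–C4 with chain and oxygen is the footprint of an alkyl-substituted ynol ether. C2, C1, C6 and C5, with oxygen on C2 and a carboxyl carbon on C1, are the footprint of a vinylketene with an ester at its terminus.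

## Retrosynthesis

19 to 18. The two phenolic O–H bonds at C2 and C4 of ring A are exchanged for O–CH3. Methyl is preferred to benzyl, whose hydrogenolysis would endanger the C–Cl bonds, and to silyl or acyl groups, which would not survive the hydroxide and Grignard steps before it. The precursor 18 is no smaller, but it no longer holds a free resorcinol. The forward reaction must cleave both ethers, including the one at C4 that has no chelation help from the ketone, and leave the C–Cl bonds and the ketone alone.

18 to 17. The C4–Cl and C5–Cl bonds of ring B are cut. Chlorinating after the ketone is in place is preferred to carrying a dichlorinated pyrrole nucleophile, which is not a practical reagent. The acyl group at C2 deactivates C3 and directs the electrophile to C4 and then C5. The precursor 17 is the parent pyrrolyl ketone. The forward reaction must deliver exactly two chlorines and only to ring B.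

17 to 13 and 14. The bond between the ketone carbon and C2 of ring B is cut, giving acid 13 (used as chloride 15) and pyrrole 14 (used as its magnesium salt 16). The other possible cut, between ring A and the ketone carbon, would need a Friedel–Crafts reaction on ring A and would discard the carboxyl carbon that the ring construction delivers in place. The forward reaction must acylate an ambident pyrrolyl anion at carbon C2, not at nitrogen or C3.

13 to 12 to 11. These are functional-group changes only: the acid goes back to its ethyl ester 12, and the two methyl ethers go back to the silyl ether and free phenol of 11. The aryl silyl ether of 11 would be lost in hydroxide, so both oxygens are converted to methyl ethers in one flask before saponification. The forward reactions must methylate a hindered, hydrogen-bonded salicylate hydroxyl and hydrolyse an ester with one ortho substituent.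

11 to 3 and 6 (key disconnection). Four ring bonds of ring A are cut: C1–C2, C2–C3, C4–C5 and C5–C6. C3–C4 survives as the triple bond of siloxyalkyne 6, and C6–C1 as the alkene of diazo enone 3. The alternative, alkylating a 2,4-dihydroxybenzoate between its oxygens, has to fight substitution at C5, and metalation sequences need several protecting-group steps. Here both precursors are open-chain, and the hydroxyl, chain, siloxy and ester groups arrive on adjacent carbons in one operation through intermediates 7, 8, 9 and 10. The forward reaction must orient the ketene–alkyne cycloaddition so that the chain-bearing carbon bonds to the ketene carbonyl carbon.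

3 to 1. The C=N2 unit is cut from the methyl carbon of commercial keto ester 1 by a diazo transfer through the trifluoroacetyl diketone 2. This is preferred to acylating a diazoalkane with an unsaturated acid chloride, because a diazoalkane adds as a dipole to a C=C bond flanked by two acceptors. The forward reaction must deprotonate the methyl group of 1 without conjugate addition and keep the E alkene.

6 to 4. The O–Si bond and one alkyne carbon are cut: ester 4 is homologated by one carbon from CH2Br2 to ynolate 5, which is silylated on oxygen. The chain of the target is bought complete in 4. The forward reaction must give O-silylation, which the bulky triisopropylsilyl chloride favours.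

## Roads not taken

Alternative 1: The cut is at the aryl–oxygen bond of one hydroxyl and at the aryl–chain bond. In the forward step the carboxylate of 4-methylpentanoic acid A3 adds to 3-methoxybenzyne A2 at the carbon remote from the methoxy group, and the aryl anion next to the methoxy group takes the acyl group, giving hydroxy ketone A1. Its merits are that ring A is bought, that the chain is placed between the two oxygens by the mechanism, and that no diazo compound or photochemistry is needed. Its weak points for this target are as follows.
- The ketone of A1 is at the wrong oxidation level and must be reduced to CH2.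
- The ether must then be cleaved to the symmetric resorcinol A4.
- The pyrrolyl ketone still has to be attached by C-acylation of A4 with an activated form of 4,5-dichloro-1H-pyrrole-2-carboxylic acid A5. That is a Friedel–Crafts or Fries reaction of a weakly electrophilic acylpyrrole on an O-nucleophilic free resorcinol.

In fairness, this road is probably shorter and brings the chlorines in ready-made, so it needs no late chlorination. The chosen plan sets against it that the carboxyl carbon is already on C1 when ring A forms. The ketone then comes from acyl substitution at a defined carbon, and no bond-forming step is spent on an oxygen that must later be removed.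

Alternative 2: The cut is inside ring B, at N1–C5 and C2–C3. In the forward step the amine of amino ketone A7 displaces dimethylamine from chlorovinamidinium salt A8, and the ketone α-carbon closes onto the remaining iminium carbon, giving the 4-chloropyrrolyl ketone A6. Its merit is that chlorine at C4 cannot be misplaced and only one chlorination, at the most reactive position C5, would remain to reach 18. Its weak points are as follows.
- A7 already contains the complete tetrasubstituted ring A, so the real problem of the target is left unsolved.
- A7 as a free base self-condenses and must be released in the flask.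
- Several steps (acid to methyl ketone, α-functionalisation, amine) are spent building a ring that pyrrole 14 supplies.
- A late chlorination and the demethylation are still needed.

This road is better only in the certainty of the C4 chlorine. The chosen plan answers with a single dichlorination in which the acyl group directs the two chlorines to C4 and C5, and with fewer steps. Alternative 2 is an alternative end-game, not a competing construction of ring A.

Alternative 3: The cut is in ring A at C1–C6 and C3–C4 (target numbering). In the forward step the central carbon of diketone A10 adds to methyl acrylate A11, and the chain-bearing α-carbon then closes onto the ester, giving the acylcyclohexanedione A9. Its merits are that the chain ends up between the two ring carbonyls, the aroyl unit is in place, both chlorines are introduced earlier on a simple pyrrole, and ring A needs no oxygen protecting groups. Its weak points are as follows.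
- The central carbon of A10 has two acidic hydrogens and can add twice.
- The Claisen closure must come from the less acidic chain-side carbon.
- Alkoxide can cleave the tricarbonyl system by retro-Claisen reaction.
- A9 must still be dehydrogenated to the aromatic level in the presence of C–Cl bonds and an electron-rich pyrrole, and the nitrogen protecting group must then be removed.

It is better than the chosen plan in avoiding a late electrophilic chlorination next to an electron-rich arene. The chosen plan sets against it that ring A is formed directly at the aromatic oxidation level, with its regiochemistry fixed by the polarity of the two partners.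

Key step: step 3

Assumption: compounds 1 and 4 are taken as catalogue chemicals, and diazo compound 3 is prepared and used cold, dilute and without storage.

## Steps

Step 1
Reactants: 1 ethyl (E)-4-oxopent-2-enoate
Product: 3 ethyl (E)-5-diazo-4-oxopent-2-enoate, via ethyl (E)-7,7,7-trifluoro-4,6-dioxohept-2-enoate 2 (not isolated)
Conditions: LiN(SiMe3)2, THF, −78 °C; CF3CO2CH2CF3; aq HCl; then 4-AcNHC6H4SO2N3, Et3N, H2O, MeCN, rt
Reagents that add atoms: 4-acetamidobenzenesulfonyl azide, CC(=O)Nc1ccc(cc1)S(=O)(=O)N=[N+]=[N-]
Why: Claisen-type trifluoroacetylation of the methyl group activates it for a detrifluoroacetylative (Regitz-type) diazo transfer, the method of choice for α′-diazo enones; no diazoalkane is present to add to the acceptor alkene, and the E geometry is untouched.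

Step 2
Reactants: 4 ethyl 5-methylhexanoate
Product: 6 triisopropyl[(6-methylhept-1-yn-1-yl)oxy]silane, via lithium 6-methylhept-1-yn-1-olate 5 (not isolated)
Conditions: CH2Br2, lithium 2,2,6,6-tetramethylpiperidide, THF, −78 °C; n-BuLi, −78 °C to rt; i-Pr3SiCl, −78 °C to rt
Reagents that add atoms: dibromomethane, BrCBr; triisopropylsilyl chloride, CC(C)[Si](Cl)(C(C)C)C(C)C
Why: Kowalski ester homologation: dibromomethyllithium adds to the ester, bromine–lithium exchange on the dibromo enolate triggers a 1,2-shift of the alkyl group to give ynolate 5, and the bulky silyl chloride should silylate 5 on oxygen.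

Step 3
Reactants: 3 ethyl (E)-5-diazo-4-oxopent-2-enoate; 6 triisopropyl[(6-methylhept-1-yn-1-yl)oxy]silane
Product: 11 ethyl 2-hydroxy-3-(4-methylpentyl)-4-[(triisopropylsilyl)oxy]benzoate, via ethyl (E)-5-oxopenta-2,4-dienoate 7 (not isolated), via ethyl (E)-3-[3-(4-methylpentyl)-4-oxo-2-[(triisopropylsilyl)oxy]cyclobut-2-en-1-yl]prop-2-enoate 8 (not isolated), via ethyl (2E,4E)-6-(4-methylpentyl)-7-oxo-5-[(triisopropylsilyl)oxy]hepta-2,4,6-trienoate 9 (not isolated), via ethyl 3-(4-methylpentyl)-2-oxo-4-[(triisopropylsilyl)oxy]cyclohexa-3,5-diene-1-carboxylate 10 (not isolated)
Conditions: hν (254 nm, Vycor), ClCH2CH2Cl, rt; then 80 °C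
Reagents that add atoms: none
Why: Irradiation expels N2 from 3 and the alkenyl group shifts to the diazo carbon (photochemical Wolff rearrangement), giving vinylketene 7 with the ester at its terminus. The chain-bearing carbon of 6, made nucleophilic by the siloxy oxygen, attacks the ketene carbonyl carbon, and the (2+2) cycloaddition closes the four-membered ring of 8. Reversible 4-pi electrocyclic opening of 8 gives dienylketene 9, of which only the isomer with the acrylate arm cis to the ketene-bearing carbon can go on. The six-membered ring closes by thermal disrotatory 6-pi electrocyclization of 9, the ketene carbon bonding to the ester-bearing alkene carbon, and dienone 10 tautomerizes to phenol 11. The closest known reaction type is the Danheiser benzannulation of α-diazo enones and aryl diazomethyl ketones with triisopropylsiloxyalkynes, which gives resorcinol monosilyl ethers by the same sequence. No stereocentre remains in 11, since the sp3 centres of 8 and 10 are lost on aromatization. The selectivity needed is the orientation of the cycloaddition, which the siloxy group secures by polarizing the alkyne; the E alkene of 3 keeps the ester on the outside of the closing triene, and the ester makes the ketene more electrophilic toward the electron-rich alkyne.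

Step 4
Reactants: 11 ethyl 2-hydroxy-3-(4-methylpentyl)-4-[(triisopropylsilyl)oxy]benzoate
Product: 12 ethyl 2,4-dimethoxy-3-(4-methylpentyl)benzoate
Conditions: CsF, K2CO3, MeI, DMF, rt to 50 °C
Reagents that add atoms: iodomethane, CI
Why: Fluoride cleaves the aryl O–Si bond and the phenoxide is methylated in the same flask, while carbonate deprotonates the hydrogen-bonded salicylate hydroxyl for a Williamson methylation; the ethyl ester is inert to these conditions.

Step 5
Reactants: 12 ethyl 2,4-dimethoxy-3-(4-methylpentyl)benzoate
Product: 13 2,4-dimethoxy-3-(4-methylpentyl)benzoic acid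
Conditions: NaOH, EtOH/H2O, 80 °C; then aq HCl
Reagents that add atoms: sodium hydroxide, [Na+].[OH-]
Why: Ordinary saponification of a benzoate with a single ortho substituent; the methyl ethers and the alkyl chain are untouched.

Step 6
Reactants: 13 2,4-dimethoxy-3-(4-methylpentyl)benzoic acid; 14 1H-pyrrole
Product: 17 [2,4-dimethoxy-3-(4-methylpentyl)phenyl](1H-pyrrol-2-yl)methanone, via 2,4-dimethoxy-3-(4-methylpentyl)benzoyl chloride 15 (not isolated), via pyrrol-1-ylmagnesium bromide 16 (not isolated)
Conditions: (COCl)2, cat. DMF, CH2Cl2, 0 °C to rt, evaporate; 14, EtMgBr, Et2O/toluene, 0 °C; then 15, −40 °C to rt; aq NH4Cl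
Reagents that add atoms: none
Why: Acid chloride formation followed by acylation of the pyrrolyl Grignard reagent, which reacts with aroyl chlorides mainly at C2 because magnesium stays on nitrogen; a second equivalent of 16 deprotonates the product and protects it from further attack.

Step 7
Reactants: 17 [2,4-dimethoxy-3-(4-methylpentyl)phenyl](1H-pyrrol-2-yl)methanone
Product: 18 (4,5-dichloro-1H-pyrrol-2-yl)[2,4-dimethoxy-3-(4-methylpentyl)phenyl]methanone
Conditions: SO2Cl2 (2 equiv), Et2O/CH2Cl2, 0 °C to rt
Reagents that add atoms: sulfuryl chloride, ClS(Cl)(=O)=O
Why: Electrophilic aromatic chlorination of a 2-acylpyrrole goes to C4 and then C5, the acyl group deactivating C3; the pyrrole is more nucleophilic than the dimethoxyarene, so two equivalents should stop at the 4,5-dichloride.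

Step 8
Reactants: 18 (4,5-dichloro-1H-pyrrol-2-yl)[2,4-dimethoxy-3-(4-methylpentyl)phenyl]methanone
Product: 19 (4,5-dichloro-1H-pyrrol-2-yl)[2,4-dihydroxy-3-(4-methylpentyl)phenyl]methanone
Conditions: BBr3 (excess), CH2Cl2, −78 °C to rt; H2O
Reagents that add atoms: none
Why: Lewis-acid ether cleavage in which bromide attacks the methyl group of the boron-complexed ether; chelation to the ketone speeds the C2 ether, excess reagent covers the basic sites and the C4 ether, and aryl chlorides and the ketone are inert.

## Compound list

1 | ethyl (E)-4-oxopent-2-enoate | CCOC(=O)/C=C/C(C)=O | starting material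
2 | ethyl (E)-7,7,7-trifluoro-4,6-dioxohept-2-enoate | CCOC(=O)/C=C/C(=O)CC(=O)C(F)(F)F | intermediate
3 | ethyl (E)-5-diazo-4-oxopent-2-enoate | CCOC(=O)/C=C/C(=O)C=[N+]=[N-] | intermediate
4 | ethyl 5-methylhexanoate | CCOC(=O)CCCC(C)C | starting material
5 | lithium 6-methylhept-1-yn-1-olate | [Li+].[O-]C#CCCCC(C)C | intermediate
6 | triisopropyl[(6-methylhept-1-yn-1-yl)oxy]silane | CC(C)CCCC#CO[Si](C(C)C)(C(C)C)C(C)C | intermediate
7 | ethyl (E)-5-oxopenta-2,4-dienoate | CCOC(=O)/C=C/C=C=O | intermediate
8 | ethyl (E)-3-[3-(4-methylpentyl)-4-oxo-2-[(triisopropylsilyl)oxy]cyclobut-2-en-1-yl]prop-2-enoate (racemic) | CCOC(=O)/C=C/C1C(=O)C(CCCC(C)C)=C1O[Si](C(C)C)(C(C)C)C(C)C | intermediate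
9 | ethyl (2E,4E)-6-(4-methylpentyl)-7-oxo-5-[(triisopropylsilyl)oxy]hepta-2,4,6-trienoate | CCOC(=O)/C=C/C=C(\C(CCCC(C)C)=C=O)O[Si](C(C)C)(C(C)C)C(C)C | intermediate
10 | ethyl 3-(4-methylpentyl)-2-oxo-4-[(triisopropylsilyl)oxy]cyclohexa-3,5-diene-1-carboxylate (racemic) | CCOC(=O)C1C=CC(O[Si](C(C)C)(C(C)C)C(C)C)=C(CCCC(C)C)C1=O | intermediate
11 | ethyl 2-hydroxy-3-(4-methylpentyl)-4-[(triisopropylsilyl)oxy]benzoate | CCOC(=O)c1ccc(O[Si](C(C)C)(C(C)C)C(C)C)c(CCCC(C)C)c1O | intermediate
12 | ethyl 2,4-dimethoxy-3-(4-methylpentyl)benzoate | CCOC(=O)c1ccc(OC)c(CCCC(C)C)c1OC | intermediate
13 | 2,4-dimethoxy-3-(4-methylpentyl)benzoic acid | OC(=O)c1ccc(OC)c(CCCC(C)C)c1OC | intermediate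
14 | 1H-pyrrole | c1cc[nH]c1 | starting material
15 | 2,4-dimethoxy-3-(4-methylpentyl)benzoyl chloride | ClC(=O)c1ccc(OC)c(CCCC(C)C)c1OC | intermediate
16 | pyrrol-1-ylmagnesium bromide | Br[Mg]n1cccc1 | intermediate
17 | [2,4-dimethoxy-3-(4-methylpentyl)phenyl](1H-pyrrol-2-yl)methanone | CC(C)CCCc1c(OC)ccc(C(=O)c2ccc[nH]2)c1OC | intermediate
18 | (4,5-dichloro-1H-pyrrol-2-yl)[2,4-dimethoxy-3-(4-methylpentyl)phenyl]methanone | CC(C)CCCc1c(OC)ccc(C(=O)c2cc(Cl)c(Cl)[nH]2)c1OC | intermediate
19 | (4,5-dichloro-1H-pyrrol-2-yl)[2,4-dihydroxy-3-(4-methylpentyl)phenyl]methanone | CC(C)CCCc1c(O)ccc(C(=O)c2cc(Cl)c(Cl)[nH]2)c1O | target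

Total step count: 8 (steps 1 and 2 run in parallel).
Longest linear sequence: 7 steps, from 1 or from 4 to 19.

## Least certain steps

Step 3 (key step). The diazo group of one molecule of 3 may add as a dipole to the doubly activated alkene of another before photolysis is complete. Light may also isomerize the E alkene of 3 or 7, after which the ester oxygen can close onto the ketene. The electrophilic ketene 7 may dimerize or be captured by traces of water faster than by 6. The fallback uses neither light nor a diazo compound. It sets out from 6 and comes back to the route at 8. Purchased diethyl glutaconate is half-saponified (KOH, one equivalent, EtOH) to (E)-5-ethoxy-5-oxopent-3-enoic acid F1. Oxalyl chloride converts F1 into ethyl (E)-5-chloro-5-oxopent-2-enoate F2. Slow addition of Et3N to F2 in the presence of 6 at room temperature generates ketene 7 by dehydrochlorination in the dark, and the ketene–ynol ether (2+2) cycloaddition should give cyclobutenone 8, which is heated at 80 °C to reach 11. The double-bond isomer of F2 would give the same ketene, so the position of the alkene in the half ester does not matter.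

Step 1. Enolization of 1 may be accompanied by conjugate self-addition, because its alkene is a strong Michael acceptor. Amine or sulfonamide may also add to the same alkene during the diazo transfer. The fallback avoids the strongly basic enolization. It sets out from 1 and comes back at 3. Acid-promoted bromination of the methyl group (Br2, CHCl3; the electron-poor alkene does not add bromine) should give ethyl (E)-5-bromo-4-oxopent-2-enoate F3. Treatment of F3 with N,N'-ditosylhydrazine and DBU in THF at 0 °C, by displacement of bromide and double elimination of sulfinate, should deliver 3.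

Step 6. Acylation may go to nitrogen or to C3 of the pyrrole in competition with C2, and the ortho-methoxy group may slow the acid chloride. The fallback replaces the metalated pyrrole by an electrophilic substitution of neutral pyrrole. It sets out from 13 and comes back at 17. Chloride 15 is treated with morpholine to give [2,4-dimethoxy-3-(4-methylpentyl)phenyl](morpholin-4-yl)methanone F4. F4 is activated with POCl3 in ClCH2CH2Cl and reacted with 14 (Vilsmeier–Haack aroylation, which attacks pyrrole at C2), and hydrolysis of the iminium salt with aqueous NaOAc should give 17.

Step 7. Chlorination may spill onto C5 of ring A, which is ortho and para to the two methoxy groups. It may also continue to C3 of the pyrrole, or stop short at the monochloride. The fallback deactivates ring A before the halogen is introduced. It sets out from 17 and comes back at 19. BBr3 in CH2Cl2 gives [2,4-dihydroxy-3-(4-methylpentyl)phenyl](1H-pyrrol-2-yl)methanone F5. Ac2O and pyridine convert F5 into 2-(4-methylpentyl)-4-(1H-pyrrole-2-carbonyl)-1,3-phenylene diacetate F6, whose ring A is far less nucleophilic than that of 17. SO2Cl2 (2 equiv) should then give 4-(4,5-dichloro-1H-pyrrole-2-carbonyl)-2-(4-methylpentyl)-1,3-phenylene diacetate F7, and K2CO3 in MeOH removes the acetates to give 19.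

## Further compounds

F1 | step 3 | (E)-5-ethoxy-5-oxopent-3-enoic acid | OC(=O)C/C=C/C(=O)OCC
F2 | step 3 | ethyl (E)-5-chloro-5-oxopent-2-enoate | CCOC(=O)/C=C/CC(Cl)=O
F3 | step 1 | ethyl (E)-5-bromo-4-oxopent-2-enoate | CCOC(=O)/C=C/C(=O)CBr
F4 | step 6 | [2,4-dimethoxy-3-(4-methylpentyl)phenyl](morpholin-4-yl)methanone | CC(C)CCCc1c(OC)ccc(C(=O)N2CCOCC2)c1OC
F5 | step 7 | [2,4-dihydroxy-3-(4-methylpentyl)phenyl](1H-pyrrol-2-yl)methanone | CC(C)CCCc1c(O)ccc(C(=O)c2ccc[nH]2)c1O
F6 | step 7 | 2-(4-methylpentyl)-4-(1H-pyrrole-2-carbonyl)-1,3-phenylene diacetate | CC(C)CCCc1c(OC(C)=O)ccc(C(=O)c2ccc[nH]2)c1OC(C)=O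
F7 | step 7 | 4-(4,5-dichloro-1H-pyrrole-2-carbonyl)-2-(4-methylpentyl)-1,3-phenylene diacetate | CC(C)CCCc1c(OC(C)=O)ccc(C(=O)c2cc(Cl)c(Cl)[nH]2)c1OC(C)=O
A1 | alternative 1 | 1-(2-hydroxy-6-methoxyphenyl)-4-methylpentan-1-one | CC(C)CCC(=O)c1c(O)cccc1OC
A2 | alternative 1 | 3-methoxybenzyne (1-methoxycyclohexa-1,3-dien-5-yne) | COC1=CC=CC#C1
A3 | alternative 1 | 4-methylpentanoic acid | CC(C)CCC(O)=O
A4 | alternative 1 | 2-(4-methylpentyl)benzene-1,3-diol | CC(C)CCCc1c(O)cccc1O
A5 | alternative 1 | 4,5-dichloro-1H-pyrrole-2-carboxylic acid | OC(=O)c1cc(Cl)c(Cl)[nH]1
A6 | alternative 2 | (4-chloro-1H-pyrrol-2-yl)[2,4-dimethoxy-3-(4-methylpentyl)phenyl]methanone | CC(C)CCCc1c(OC)ccc(C(=O)c2cc(Cl)c[nH]2)c1OC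
A7 | alternative 2 | 2-amino-1-[2,4-dimethoxy-3-(4-methylpentyl)phenyl]ethan-1-one | CC(C)CCCc1c(OC)ccc(C(=O)CN)c1OC
A8 | alternative 2 | 2-chloro-1,3-bis(dimethylamino)trimethinium hexafluorophosphate | CN(C)C=C(Cl)C=[N+](C)C.F[P-](F)(F)(F)(F)F
A9 | alternative 3 | 4-[4,5-dichloro-1-(2-trimethylsilylethoxymethyl)pyrrole-2-carbonyl]-2-(4-methylpentyl)cyclohexane-1,3-dione | CC(C)CCCC1C(=O)CCC(C(=O)c2cc(Cl)c(Cl)n2COCC[Si](C)(C)C)C1=O
A10 | alternative 3 | 1-[4,5-dichloro-1-(2-trimethylsilylethoxymethyl)pyrrol-2-yl]-8-methylnonane-1,3-dione | CC(C)CCCCC(=O)CC(=O)c1cc(Cl)c(Cl)n1COCC[Si](C)(C)C
A11 | alternative 3 | methyl acrylate | C=CC(=O)OC
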